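The route rests on disconnecting the cis C3=C4 olefin of the 2H-pyran ring, the alkene that lies between the quaternary gem-dimethyl carbon C2 (bound to O1) and the arene carbon C4a. Ring-closing olefin metathesis forges this bond and closes the pyran ring in one operation, with ethylene as the only by-product. Its precursor is a fully substituted 2,6-dihydroxybenzophenone carrying a vinyl group at C5, a 1,1-dimethylallyl ether on O4 and the prenyl group at C3. It is assembled on a Hoesch-derived phloroglucinol ketone by iodination/Stille vinylation, C-prenylation and palladium-catalysed O-tert-prenylation, with the B-ring phenol masked as a pivalate.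

Key step: step 7

Remark: the target has no stereocentre and its only stereo-relevant element, the endocyclic C3=C4 olefin, is necessarily cis, so the structure is achiral and no enantiocontrol is needed.

Step 1
Reactants: 1 3-hydroxybenzonitrile
Product: 2 3-cyanophenyl pivalate
Conditions: PivCl, Et3N, DMAP (cat.), CH2Cl2, 0 °C to rt
Reagents that add atoms: pivaloyl chloride, CC(C)(C)C(Cl)=O
Why: DMAP-catalysed esterification of the phenol gives a hindered aryl ester that should withstand the acid, the amidine base and the Pd(0) of the later steps and keeps the B-ring oxygen out of every alkylation.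

Step 2
Reactants: 2 3-cyanophenyl pivalate; 3 phloroglucinol (anhydrous)
Product: 5 3-(2,4,6-trihydroxybenzoyl)phenyl pivalate, via ketiminium chloride 4 (not isolated)
Conditions: ZnCl2, HCl (g), Et2O, 0 °C; then H2O, 90 °C
Reagents that add atoms: water, O
Why: Houben–Hoesch reaction: the nitrile activated by HCl acylates the very electron-rich phloroglucinol once at carbon (the ketiminium salt is deactivated towards a second attack), and hot water hydrolyses the ketiminium salt to the ketone while the hindered pivalate should survive the weakly acidic medium.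

Step 3
Reactants: 5 3-(2,4,6-trihydroxybenzoyl)phenyl pivalate
Product: 6 3-(2,4,6-trihydroxy-3-iodobenzoyl)phenyl pivalate
Conditions: NIS (1.0 equiv), MeCN, 0 °C, dark
Reagents that add atoms: N-iodosuccinimide, O=C1CCC(=O)N1I
Why: Electrophilic aromatic iodination: the acylphloroglucinol ring is far more nucleophilic than the acyl- and acyloxy-substituted B ring, its two free positions are equivalent, and one equivalent of NIS at 0 °C should stop mainly at the mono-iodide.

Step 4
Reactants: 6 3-(2,4,6-trihydroxy-3-iodobenzoyl)phenyl pivalate
Product: 7 3-(2,4,6-trihydroxy-3-vinylbenzoyl)phenyl pivalate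
Conditions: Bu3SnCH=CH2, Pd(PPh3)4 (5 mol%), BHT (cat.), DMF, 80 °C
Reagents that add atoms: tributyl(vinyl)stannane, C=C[Sn](CCCC)(CCCC)CCCC
Why: Stille cross-coupling under neutral conditions tolerates the free phenols, the diaryl ketone and the pivalate and replaces iodine by the vinyl group.

Step 5
Reactants: 7 3-(2,4,6-trihydroxy-3-vinylbenzoyl)phenyl pivalate
Product: 8 3-[2,4,6-trihydroxy-3-(3-methylbut-2-en-1-yl)-5-vinylbenzoyl]phenyl pivalate
Conditions: prenyl bromide (1.05 equiv), DBU (1.1 equiv), THF, 0 °C to rt
Reagents that add atoms: prenyl bromide, CC(C)=CCBr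
Why: Base-mediated C-prenylation of a 2,4,6-trihydroxyacylphenone: DBU ionises the most acidic 4-OH and the ambident phenoxide is alkylated (SN2) at the only unsubstituted ring carbon, ortho to the phenoxide oxygen.

Step 6
Reactants: 8 3-[2,4,6-trihydroxy-3-(3-methylbut-2-en-1-yl)-5-vinylbenzoyl]phenyl pivalate
Product: 9 3-[2,6-dihydroxy-4-(2-methylbut-3-en-2-yloxy)-3-(3-methylbut-2-en-1-yl)-5-vinylbenzoyl]phenyl pivalate
Conditions: tert-butyl 2-methylbut-3-en-2-yl carbonate (1.2 equiv), Pd(PPh3)4 (5 mol%), THF, 0 °C
Reagents that add atoms: tert-butyl 2-methylbut-3-en-2-yl carbonate, CC(C)(C)OC(=O)OC(C)(C)C=C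
Why: Tsuji–Trost O-allylation (decarboxylative reverse prenylation): the tert-butoxide released from the carbonate deprotonates the 4-OH, the only hydroxyl not hydrogen-bonded to the benzoyl carbonyl and the most acidic one, and the phenoxide attacks the more substituted terminus of the π-(1,1-dimethylallyl)palladium complex under kinetic control at 0 °C.

Step 7
Reactants: 9 3-[2,6-dihydroxy-4-(2-methylbut-3-en-2-yloxy)-3-(3-methylbut-2-en-1-yl)-5-vinylbenzoyl]phenyl pivalate
Product: 10 3-[5,7-dihydroxy-2,2-dimethyl-8-(3-methylbut-2-en-1-yl)-2H-chromene-6-carbonyl]phenyl pivalate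
Conditions: Grubbs II catalyst (5 mol%), CH2Cl2 (0.005 M), 40 °C
Reagents that add atoms: none
Why: Ring-closing olefin metathesis: the ruthenium carbene loads on the monosubstituted styrenyl vinyl group at C5, the resulting arylidene adds [2+2] to the vinyl group of the neighbouring 1,1-dimethylallyl ether, and cycloreversion of the ruthenacyclobutane expels ethylene and leaves the C3=C4 double bond. The closest known reaction type is the ring-closing metathesis of 2-(allyloxy)styrenes to 2H-chromenes. The six-membered 2H-pyran ring is closed by metathesis of two terminal olefins held ortho to each other on the arene, helped by the gem-dimethyl group (Thorpe–Ingold effect) and by the flanking prenyl group that pushes the ether arm towards the vinyl group. No stereocentre is formed, and the ring enforces the cis geometry of the new olefin. The step needs chemoselectivity for the two monosubstituted olefins over the trisubstituted prenyl olefin (which could close a seven-membered oxepine with loss of isobutene) and ring closure over dimerisation. The much slower metathesis of trisubstituted olefins, the kinetic preference for the six-membered ring and high dilution should secure both, while the chelated phenols, the diaryl ketone and the pivalate are tolerated by the catalyst.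

Step 8
Reactants: 10 3-[5,7-dihydroxy-2,2-dimethyl-8-(3-methylbut-2-en-1-yl)-2H-chromene-6-carbonyl]phenyl pivalate
Product: 11 [5,7-dihydroxy-2,2-dimethyl-8-(3-methylbut-2-en-1-yl)-2H-chromen-6-yl](3-hydroxyphenyl)methanone
Conditions: K2CO3, MeOH (degassed), rt; aq. NH4Cl work-up
Reagents that add atoms: none
Why: Base-catalysed methanolysis (transesterification) of the aryl pivalate frees the 3'-phenol under conditions that leave the chromene, the prenyl group and the chelated phenols untouched, and the buffered work-up avoids acid-induced cyclisation of the prenyl group onto the neighbouring phenol.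

Compound list
1 | 3-hydroxybenzonitrile | N#Cc1cccc(O)c1 | starting material
2 | 3-cyanophenyl pivalate | CC(C)(C)C(=O)Oc1cccc(C#N)c1 | intermediate
3 | phloroglucinol (benzene-1,3,5-triol) | Oc1cc(O)cc(O)c1 | starting material
4 | [3-(pivaloyloxy)phenyl](2,4,6-trihydroxyphenyl)methaniminium chloride | CC(C)(C)C(=O)Oc1cccc(c1)C(=[NH2+])c1c(O)cc(O)cc1O.[Cl-] | intermediate
5 | 3-(2,4,6-trihydroxybenzoyl)phenyl pivalate | CC(C)(C)C(=O)Oc1cccc(c1)C(=O)c1c(O)cc(O)cc1O | intermediate
6 | 3-(2,4,6-trihydroxy-3-iodobenzoyl)phenyl pivalate | CC(C)(C)C(=O)Oc1cccc(c1)C(=O)c1c(O)cc(O)c(I)c1O | intermediate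
7 | 3-(2,4,6-trihydroxy-3-vinylbenzoyl)phenyl pivalate | CC(C)(C)C(=O)Oc1cccc(c1)C(=O)c1c(O)cc(O)c(C=C)c1O | intermediate
8 | 3-[2,4,6-trihydroxy-3-(3-methylbut-2-en-1-yl)-5-vinylbenzoyl]phenyl pivalate | CC(C)(C)C(=O)Oc1cccc(c1)C(=O)c1c(O)c(CC=C(C)C)c(O)c(C=C)c1O | intermediate
9 | 3-[2,6-dihydroxy-4-(2-methylbut-3-en-2-yloxy)-3-(3-methylbut-2-en-1-yl)-5-vinylbenzoyl]phenyl pivalate | CC(C)(C)C(=O)Oc1cccc(c1)C(=O)c1c(O)c(CC=C(C)C)c(OC(C)(C)C=C)c(C=C)c1O | intermediate
10 | 3-[5,7-dihydroxy-2,2-dimethyl-8-(3-methylbut-2-en-1-yl)-2H-chromene-6-carbonyl]phenyl pivalate | CC(C)(C)C(=O)Oc1cccc(c1)C(=O)c1c(O)c(CC=C(C)C)c2OC(C)(C)C=Cc2c1O | intermediate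
11 | [5,7-dihydroxy-2,2-dimethyl-8-(3-methylbut-2-en-1-yl)-2H-chromen-6-yl](3-hydroxyphenyl)methanone | CC(C)=CCc1c(O)c(C(=O)c2cccc(O)c2)c(O)c2c1OC(C)(C)C=C2 | target

Total step count: 8
Longest linear sequence: 8 steps (1 to 11; phloroglucinol 3 enters at step 2)

Steps most likely to fail

Step 6. The 4-OH is flanked by two ortho substituents, so etherification may be slow. Reversible ionisation of the π-allyl complex could then funnel material to the linear O-prenyl ether or to dearomatising C-allylation. The fallback sets out from 8 and builds the tertiary ether in two irreversible operations. Copper-catalysed propargylation (3-chloro-3-methylbut-1-yne, DBU, CuCl2 cat., MeCN, 0 °C) should give 3-[2,6-dihydroxy-4-(2-methylbut-3-yn-2-yloxy)-3-(3-methylbut-2-en-1-yl)-5-vinylbenzoyl]phenyl pivalate F1 through a sterically slender copper allenylidene. Lindlar semi-hydrogenation (H2, Pd/CaCO3–Pb, quinoline, EtOAc, stopped after one equivalent of hydrogen) should reduce only the terminal alkyne and comes back to the route at 9.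

Step 5. O-prenylation or geminal (dearomatising) C-alkylation may outrun the attack at the free ring carbon. The fallback sets out from 7 and delivers the prenyl group by a sigmatropic route. Pd-catalysed O-tert-prenylation at the 4-OH (conditions of step 6) should give 3-[2,6-dihydroxy-4-(2-methylbut-3-en-2-yloxy)-3-vinylbenzoyl]phenyl pivalate F2. An aromatic Claisen rearrangement (toluene, 110 °C, BHT) should then transfer the allyl unit with allylic inversion to the only ortho carbon that can rearomatise, which comes back to the route at 8.

Step 7. The catalyst may engage the prenyl olefin (seven-membered ring closure with loss of isobutene, or truncation by ethenolysis), or the hindered diene may oligomerise. The fallback sets out from 7 and closes the ring before the prenyl group is present. Compound 7 would be converted into the 1,1-dimethylallyl ether F2 as described above. Metathesis of F2 (Grubbs II, CH2Cl2, 40 °C), which holds only the two terminal olefins, should give 3-(5,7-dihydroxy-2,2-dimethyl-2H-chromene-6-carbonyl)phenyl pivalate F3. C-Prenylation of its sodium phenoxide in a non-polar medium (NaH, prenyl bromide, toluene, rt) at C8, the only free ring carbon, would come back to the route at 10.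

Further compounds
F1 | step 6 | 3-[2,6-dihydroxy-4-(2-methylbut-3-yn-2-yloxy)-3-(3-methylbut-2-en-1-yl)-5-vinylbenzoyl]phenyl pivalate | CC(C)(C)C(=O)Oc1cccc(c1)C(=O)c1c(O)c(CC=C(C)C)c(OC(C)(C)C#C)c(C=C)c1O
F2 | step 5 | 3-[2,6-dihydroxy-4-(2-methylbut-3-en-2-yloxy)-3-vinylbenzoyl]phenyl pivalate | CC(C)(C)C(=O)Oc1cccc(c1)C(=O)c1c(O)cc(OC(C)(C)C=C)c(C=C)c1O
F3 | step 7 | 3-(5,7-dihydroxy-2,2-dimethyl-2H-chromene-6-carbonyl)phenyl pivalate | CC(C)(C)C(=O)Oc1cccc(c1)C(=O)c1c(O)cc2OC(C)(C)C=Cc2c1O
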